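The earlier runs and the new flask are calculated from invented constants; scatter was added.

| flask | substrate | remark | time |
|---|---|---|---|
| Thursday's | 20 mM | the very flask that is asked about, followed so far |  |
| Sunday's | 13 mM | run made earlier |  |
| flask | 20 mM |  | 15 d |

- Thursday's (time / d: target / %, substrate / %): 0.250: 40.5, 56.7; 0.417: 54.6, 37.6; 0.833: 66.8, 13.2; 1.25: 63.6, 4.4; 2.50: 52.6, 1.4; 5.00: 46.0, 0
- Sunday's (time / d: target / %, substrate / %): 0.250: 41.1, 56.4; 0.417: 54.9, 38.3; 0.833: 66.7, 12.6; 1.67: 60.1, 2.4; 3.00: 50.4, 1.4; 6.00: 45.2, 0.2

(readings scatter by 1 percentage point)

**The question.** When does this flask hold most target, and how long does it stay near that amount?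

- time, not beyond 15 d, at which the flask holds most target
- the amount of target, in percent of the substrate charged, at that time
- earliest time at which at least nineteen twentieths of that best amount are there, in d
- latest time at which they still are, in d



**In the flask.** Thursday's flask, charged at 20 mM, gave its highest reading of target, 66.8%, at 0.833 d, and its later readings fall. Sunday's run, charged at 13 mM, reads 66.7% at that same time, so between these two charges the percentages do not shift beyond the scatter.

**What comes.** The fall slows in both runs, so I take it to end and freeze it there. The last readings, 46.0% and 45.2%, each good to 1 percentage point, average to the late share, the part of the charge that stays target once the fall ends: 45.6%. For Thursday's flask that means c(target) of about 9.12 mM, and the late share stands 21 points under the highest reading. I expect no second rise, so I would not hold this flask on in hope of more.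

**The forecast.** The forecast gives 67.2% at 0.9 d, with the asked share of that amount held from 0.61 d to 1.3 d, and it reads the fall as “a reversible loss”.

**The result.** The flask gives 66.2% at 0.916 d, with the asked share of that amount held from 0.614 d to 1.38 d, so the forecast stands within its margins.

    target ⇌ isomer of the product (K = 1.20, k = 0.0240 h⁻¹)
    substrate → target (k = 0.0970 h⁻¹)

**Next flask.** The peak is kinetic control and the late level thermodynamic control: at 15.0 d this flask holds 45.5% target beside 54.5% isomer of the product. A neighbour flask charged with 8.0 mM gets the same reckoning, the late share times its charge, which gives c(target) of about 3.65 mM. That neighbour reaches 66.2% at best and ends at 15.0 d with 45.5% target, a c(target) of 3.64 mM.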